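**Retrosynthetic overview**
- Target ⇐ hydroquinone acid (site-selective O-acetylation) ⇐ bis-pivalate 2-hydroxyethyl ester (saponification).
- Key step: one acid-initiated cation–olefin bicyclisation of an acyclic E,E-diene chain that ends in a sacrificial ketal-bearing cyclohexene (ring A), terminated by Grob fragmentation of ring A. It delivers both decalin rings, the isopropylidene, the acid side chain and all five stereocentres.
- Ring order: ring C (benzyl-bearing) closes first and ring B second, in the same operation. Ring A is carried in from 2,2-dimethylcyclohexane-1,3-dione and is opened, not formed.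
- Polyene ⇐ B-alkyl Suzuki coupling of the ring-A enol triflate with a diene arm ⇐ carboalumination/vinylation of an aryl enyne.
- Aryl enyne ⇐ ortho-C-allylation of methylhydroquinone mono-pivalate with an E allylic bromide ⇐ E-1,4-dibromo-2,3-dimethylbut-2-ene + propargyl dianion.

Assumption: the sense of induction of the chiral acid in step 9 must be fixed by experiment; the catalyst enantiomer is taken to be the one that delivers the configuration shown.

Decalin numbering used below: C1 (CH bearing the acid chain), C2 (isopropylidene), C4a (CH), C5 (quaternary, benzyl), C6 (CHMe), C8a (quaternary Me).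

**Step 1**
Reactants: 1 2,3-dimethylbuta-1,3-diene
Product: 2 (2E)-1,4-dibromo-2,3-dimethylbut-2-ene
Conditions: Br2 (1.0 equiv), CHCl3, −20 °C, dark; recrystallise from hexane
Reagents that add atoms: bromine, BrBr
Why: electrophilic 1,4-(conjugate) addition of bromine under thermodynamic control gives the crystalline trans dibromide, which fixes the E geometry of the future tetrasubstituted alkene; no stereocentre is formed.

**Step 2**
Reactants: 2 (2E)-1,4-dibromo-2,3-dimethylbut-2-ene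
Product: 3 (5E)-7-bromo-5,6-dimethylhept-5-en-1-yne
Conditions: propargyl bromide, n-BuLi (2.0 equiv), TMEDA, Et2O, −78 °C; then 2 (3 equiv), THF, −78 → −30 °C; aq. NH4Cl; use at once
Reagents that add atoms: propargyl bromide, C#CCBr
Why: SN2 alkylation by the propargylic carbon of 1,3-dilithiopropyne (made in the flask) at one primary allylic bromide, with excess 2 holding it at mono-substitution and γ-attack disfavoured because it would create a quaternary carbon, so the E alkene is kept.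

**Step 3**
Reactants: 4 2-methylbenzene-1,4-diol
Product: 5 4-hydroxy-3-methylphenyl 2,2-dimethylpropanoate
Conditions: t-BuCOCl (1.0 equiv), pyridine, CH2Cl2, −30 → 0 °C
Reagents that add atoms: pivaloyl chloride, CC(C)(C)C(Cl)=O
Why: sterically controlled mono-O-acylation with a bulky acid chloride takes the hydroxyl that is not flanked by the methyl group.

**Step 4**
Reactants: 5 4-hydroxy-3-methylphenyl 2,2-dimethylpropanoate; 3 (5E)-7-bromo-5,6-dimethylhept-5-en-1-yne
Product: 8 2-[(2E)-2,3-dimethylhept-2-en-6-yn-1-yl]-6-methyl-1,4-phenylene bis(2,2-dimethylpropanoate), via sodium phenolate salt 6 (not isolated), via C-allylated phenol 7 (not isolated)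
Conditions: NaH (1.0 equiv), toluene, 0 °C → rt; 3 (1.1 equiv), rt → 50 °C; then t-BuCOCl, Et3N, DMAP (cat.), rt
Reagents that add atoms: pivaloyl chloride, CC(C)(C)C(Cl)=O
Why: ortho-selective C-allylation of a sodium phenoxide in a non-polar solvent (tight ion pair, para and one ortho position blocked) by SN2 at the primary allylic bromide keeps the E alkene, and DMAP-catalysed O-acylation then caps the hindered phenol.

**Step 5**
Reactants: 8 2-[(2E)-2,3-dimethylhept-2-en-6-yn-1-yl]-6-methyl-1,4-phenylene bis(2,2-dimethylpropanoate)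
Product: 10 2-methyl-6-[(2E,6E)-2,3,6-trimethylnona-2,6,8-trien-1-yl]-1,4-phenylene bis(2,2-dimethylpropanoate), via alkenyldimethylalane 9 (not isolated)
Conditions: Me3Al (3 equiv), Cp2ZrCl2 (20 mol %), H2O (1 equiv), CH2Cl2, −25 °C; then CH2=CHBr, ZnCl2, Pd(PPh3)4 (5 mol %), THF, rt
Reagents that add atoms: trimethylaluminium, C[Al](C)C; vinyl bromide, C=CBr
Why: Negishi zirconium-catalysed carboalumination adds Me and Al syn across the terminal alkyne (Me to the internal carbon) to give the E trisubstituted alkenylalane, and the palladium-catalysed cross-coupling with vinyl bromide proceeds with retention.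

**Step 6**
Reactants: 11 2,2-dimethylcyclohexane-1,3-dione
Product: 12 6,6-dimethyl-1,4-dioxaspiro[4.5]decan-7-one
Conditions: HOCH2CH2OH (1.1 equiv), TsOH·H2O (cat.), benzene, reflux, Dean–Stark
Reagents that add atoms: ethylene glycol, OCCO
Why: acid-catalysed ketalisation with azeotropic water removal stops at the mono-ketal because the remaining carbonyl is then flanked by a quaternary carbon next to the spiro ketal.

**Step 7**
Reactants: 12 6,6-dimethyl-1,4-dioxaspiro[4.5]decan-7-one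
Product: 14 6,6-dimethyl-1,4-dioxaspiro[4.5]dec-7-en-7-yl trifluoromethanesulfonate, via potassium enolate 13 (not isolated)
Conditions: KN(SiMe3)2, THF, −78 °C; PhNTf2, −78 → 0 °C
Reagents that add atoms: N-phenylbis(trifluoromethanesulfonimide), O=S(=O)(N(c1ccccc1)S(=O)(=O)C(F)(F)F)C(F)(F)F
Why: the ketone has one enolisable α-position only (the other is quaternary), so enolate O-triflation gives a single enol triflate.

**Step 8**
Reactants: 10 2-methyl-6-[(2E,6E)-2,3,6-trimethylnona-2,6,8-trien-1-yl]-1,4-phenylene bis(2,2-dimethylpropanoate); 14 6,6-dimethyl-1,4-dioxaspiro[4.5]dec-7-en-7-yl trifluoromethanesulfonate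
Product: 16 2-[(2E,6E)-9-(6,6-dimethyl-1,4-dioxaspiro[4.5]dec-7-en-7-yl)-2,3,6-trimethylnona-2,6-dien-1-yl]-6-methyl-1,4-phenylene bis(2,2-dimethylpropanoate), via B-alkyl-9-BBN adduct 15 (not isolated)
Conditions: 9-BBN dimer, THF, 0 °C → rt; then 14, PdCl2(dppf) (5 mol %), AsPh3, Cs2CO3, DMF/THF/H2O, rt
Reagents that add atoms: none
Why: 9-BBN hydroborates only the monosubstituted terminal alkene (anti-Markovnikov), and the B-alkyl Suzuki–Miyaura coupling joins the primary alkylborane to the enol triflate with all alkene geometries retained.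

**Step 9**
Reactants: 16 2-[(2E,6E)-9-(6,6-dimethyl-1,4-dioxaspiro[4.5]dec-7-en-7-yl)-2,3,6-trimethylnona-2,6-dien-1-yl]-6-methyl-1,4-phenylene bis(2,2-dimethylpropanoate)
Product: 18 2-hydroxyethyl 3-[(1S,4aR,5S,6S,8aR)-5-({2,5-bis[(2,2-dimethylpropanoyl)oxy]-3-methylphenyl}methyl)-5,6,8a-trimethyl-2-(propan-2-ylidene)decahydronaphthalen-1-yl]propanoate, via dioxolanylium ion 17 (not isolated)
Conditions: imidodiphosphorimidate Brønsted acid [two 3,3'-bis(perfluoro-2-naphthyl)-BINOL units of like configuration, N-triflyl groups] (5 mol %, its enantiomer chosen to give 18), (CF3)3COH/CH2Cl2, 4 Å sieves, −40 °C; then aq. NaHCO3, 0 °C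
Reagents that add atoms: water, O
Why: Proposed new method: the confined chiral acid protonates the tetrasubstituted (most electron-rich) alkene at the future C6 on one enantioface while the central alkene attacks the future C5 on the opposite face (concerted anti addition through a chair–chair fold, so the new H at C6 is equatorial and the C6 methyl axial, the E geometry puts the C5 methyl axial and the benzyl group equatorial, the E trisubstituted alkene gives the trans fusion with axial C8a methyl and C4a hydrogen, and the ring-A alkene attacks the C8a cation with its ring CH2 equatorial, which sets C1), after which the tertiary cation at C2 is discharged by Grob-type fragmentation of the gem-dimethyl carbon–ketal carbon bond to give the isopropylidene and a dioxolanylium ion that water opens to the 2-hydroxyethyl ester; the closest known reactions are chiral-Brønsted-acid-catalysed protonation-initiated cation–olefin polycyclisation and the Grob (retro-Prins) fragmentation of 1,3-dioxygenated cations.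

**Step 10**
Reactants: 18 2-hydroxyethyl 3-[(1S,4aR,5S,6S,8aR)-5-({2,5-bis[(2,2-dimethylpropanoyl)oxy]-3-methylphenyl}methyl)-5,6,8a-trimethyl-2-(propan-2-ylidene)decahydronaphthalen-1-yl]propanoate
Product: 19 3-[(1S,4aR,5S,6S,8aR)-5-[(2,5-dihydroxy-3-methylphenyl)methyl]-5,6,8a-trimethyl-2-(propan-2-ylidene)decahydronaphthalen-1-yl]propanoic acid
Conditions: KOH (10 equiv), MeOH/H2O (degassed, Na2S2O4), 65 °C; then 1 M HCl, 0 °C
Reagents that add atoms: potassium hydroxide, [K+].[OH-]
Why: saponification (acyl substitution) cleaves the alkyl ester and both aryl pivalates; no stereocentre is α to a carbonyl, and exclusion of oxygen with dithionite keeps the hydroquinone from oxidising.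

**Step 11**
Reactants: 19 3-[(1S,4aR,5S,6S,8aR)-5-[(2,5-dihydroxy-3-methylphenyl)methyl]-5,6,8a-trimethyl-2-(propan-2-ylidene)decahydronaphthalen-1-yl]propanoic acid
Product: 20 3-[(1S,4aR,5S,6S,8aR)-5-{[5-(acetyloxy)-2-hydroxy-3-methylphenyl]methyl}-5,6,8a-trimethyl-2-(propan-2-ylidene)decahydronaphthalen-1-yl]propanoic acid (CNP0144688.1)
Conditions: Ac2O (1.05 equiv), pyridine, CH2Cl2, −20 °C; aqueous work-up
Reagents that add atoms: acetic anhydride, CC(=O)OC(C)=O
Why: site-selective O-acetylation (nucleophilic acyl substitution) at the unhindered 5-hydroxyl, the 2-hydroxyl being flanked by the methyl and the neopentyl-type benzyl group, with any mixed anhydride hydrolysed at work-up.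

**Compound list**
1 | 2,3-dimethylbuta-1,3-diene | C=C(C)C(C)=C | starting material
2 | (2E)-1,4-dibromo-2,3-dimethylbut-2-ene | BrC/C(C)=C(C)/CBr | intermediate
3 | (5E)-7-bromo-5,6-dimethylhept-5-en-1-yne | C#CCC/C(C)=C(C)/CBr | intermediate
4 | 2-methylbenzene-1,4-diol | Cc1cc(O)ccc1O | starting material
5 | 4-hydroxy-3-methylphenyl 2,2-dimethylpropanoate | Cc1cc(OC(=O)C(C)(C)C)ccc1O | intermediate
6 | sodium 2-methyl-4-[(2,2-dimethylpropanoyl)oxy]phenolate | Cc1cc(OC(=O)C(C)(C)C)ccc1[O-].[Na+] | intermediate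
7 | 3-[(2E)-2,3-dimethylhept-2-en-6-yn-1-yl]-4-hydroxy-5-methylphenyl 2,2-dimethylpropanoate | C#CCC/C(C)=C(C)/Cc1cc(OC(=O)C(C)(C)C)cc(C)c1O | intermediate
8 | 2-[(2E)-2,3-dimethylhept-2-en-6-yn-1-yl]-6-methyl-1,4-phenylene bis(2,2-dimethylpropanoate) | C#CCC/C(C)=C(C)/Cc1cc(OC(=O)C(C)(C)C)cc(C)c1OC(=O)C(C)(C)C | intermediate
9 | dimethyl[(1E,5E)-7-{2,5-bis[(2,2-dimethylpropanoyl)oxy]-3-methylphenyl}-2,5,6-trimethylhepta-1,5-dien-1-yl]alane | C[Al](C)/C=C(\C)CC/C(C)=C(C)/Cc1cc(OC(=O)C(C)(C)C)cc(C)c1OC(=O)C(C)(C)C | intermediate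
10 | 2-methyl-6-[(2E,6E)-2,3,6-trimethylnona-2,6,8-trien-1-yl]-1,4-phenylene bis(2,2-dimethylpropanoate) | C=C/C=C(\C)CC/C(C)=C(C)/Cc1cc(OC(=O)C(C)(C)C)cc(C)c1OC(=O)C(C)(C)C | intermediate
11 | 2,2-dimethylcyclohexane-1,3-dione | CC1(C)C(=O)CCCC1=O | starting material
12 | 6,6-dimethyl-1,4-dioxaspiro[4.5]decan-7-one | CC1(C)C(=O)CCCC12OCCO2 | intermediate
13 | potassium 6,6-dimethyl-1,4-dioxaspiro[4.5]dec-7-en-7-olate | CC1(C)C([O-])=CCCC12OCCO2.[K+] | intermediate
14 | 6,6-dimethyl-1,4-dioxaspiro[4.5]dec-7-en-7-yl trifluoromethanesulfonate | CC1(C)C(OS(=O)(=O)C(F)(F)F)=CCCC12OCCO2 | intermediate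
15 | 2-[(2E,6E)-9-(9-borabicyclo[3.3.1]nonan-9-yl)-2,3,6-trimethylnona-2,6-dien-1-yl]-6-methyl-1,4-phenylene bis(2,2-dimethylpropanoate) | B1(CC/C=C(\C)CC/C(C)=C(C)/Cc2cc(OC(=O)C(C)(C)C)cc(C)c2OC(=O)C(C)(C)C)C2CCCC1CCC2 | intermediate
16 | 2-[(2E,6E)-9-(6,6-dimethyl-1,4-dioxaspiro[4.5]dec-7-en-7-yl)-2,3,6-trimethylnona-2,6-dien-1-yl]-6-methyl-1,4-phenylene bis(2,2-dimethylpropanoate) | CC1(C)C(CC/C=C(\C)CC/C(C)=C(C)/Cc2cc(OC(=O)C(C)(C)C)cc(C)c2OC(=O)C(C)(C)C)=CCCC13OCCO3 | intermediate
17 | 2-{2-[(1S,4aR,5S,6S,8aR)-5-({2,5-bis[(2,2-dimethylpropanoyl)oxy]-3-methylphenyl}methyl)-5,6,8a-trimethyl-2-(propan-2-ylidene)decahydronaphthalen-1-yl]ethyl}-1,3-dioxolan-2-ylium (counter-ion: conjugate base of the acid catalyst) | CC(C)(C)C(=O)Oc1cc(C)c(OC(=O)C(C)(C)C)c(C[C@]2(C)[C@H]3CCC(=C(C)C)[C@@H](CCC4=[O+]CCO4)[C@]3(C)CC[C@@H]2C)c1 | intermediate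
18 | 2-hydroxyethyl 3-[(1S,4aR,5S,6S,8aR)-5-({2,5-bis[(2,2-dimethylpropanoyl)oxy]-3-methylphenyl}methyl)-5,6,8a-trimethyl-2-(propan-2-ylidene)decahydronaphthalen-1-yl]propanoate | CC(C)(C)C(=O)Oc1cc(C)c(OC(=O)C(C)(C)C)c(C[C@]2(C)[C@H]3CCC(=C(C)C)[C@@H](CCC(=O)OCCO)[C@]3(C)CC[C@@H]2C)c1 | intermediate
19 | 3-[(1S,4aR,5S,6S,8aR)-5-[(2,5-dihydroxy-3-methylphenyl)methyl]-5,6,8a-trimethyl-2-(propan-2-ylidene)decahydronaphthalen-1-yl]propanoic acid | Oc1cc(C)c(O)c(C[C@]2(C)[C@H]3CCC(=C(C)C)[C@@H](CCC(=O)O)[C@]3(C)CC[C@@H]2C)c1 | intermediate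
20 | 3-[(1S,4aR,5S,6S,8aR)-5-{[5-(acetyloxy)-2-hydroxy-3-methylphenyl]methyl}-5,6,8a-trimethyl-2-(propan-2-ylidene)decahydronaphthalen-1-yl]propanoic acid | CC(=O)Oc1cc(C)c(O)c(C[C@]2(C)[C@H]3CCC(=C(C)C)[C@@H](CCC(=O)O)[C@]3(C)CC[C@@H]2C)c1 | target

**Step count and risk**
Total steps: 11. Longest linear sequence: 8 steps (1 → 2 → 3 → 8 → 10 → 16 → 18 → 19 → 20, i.e. steps 1, 2, 4, 5, 8, 9, 10, 11).

Most likely to fail, step 9 (cascade). Risks: unknown enantioselectivity for a tetrasubstituted initiating alkene; stepwise leakage that erodes the C5/C6 relationship; premature fragmentation by protonation of the ring-A alkene; reversible ketal ionisation. The fallback sets out from 16 and returns at 19. It swaps the ketal/dioxolanylium terminus for a hydroxyl-driven retro-Prins terminus and the catalytic acid for a stoichiometric chiral Lewis-acid-assisted Brønsted acid. Ketal hydrolysis of 16 (pyridinium p-toluenesulfonate, acetone/H2O) gives the ring-A ketone F1. Reduction (NaBH4, CeCl3·7H2O, MeOH) gives the ring-A alcohol F2, whose carbinol configuration is irrelevant. Cyclisation with 2-methoxy-2'-hydroxy-1,1'-binaphthyl of the appropriate handedness and SnCl4 (toluene, −78 °C) gives the seco-aldehyde F3. Pinnick oxidation (NaClO2, NaH2PO4, 2-methylbut-2-ene) gives the bis-pivalate acid F4, and KOH saponification as in step 10 gives 19.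

Second, step 4 (phenoxide C-allylation). Risks: O-allylation and modest yield. The fallback sets out from 5 and returns at 8. NBS bromination ortho to the free hydroxyl gives the bromophenol F5. Pivaloylation (t-BuCOCl, Et3N, DMAP) gives the bromo bis-pivalate F6. Miyaura borylation (B2pin2, PdCl2(dppf), KOAc, dioxane, 80 °C) gives the aryl pinacol boronate F7. Allyl–aryl Suzuki coupling of F7 with 3 (Pd(PPh3)4, K3PO4, THF/H2O, 50 °C) gives 8.

Third, step 8 (hydroboration of the conjugated diene arm and B-alkyl coupling). Risks: allylic borane formation or double hydroboration. The fallback sets out from 8 (with 14 as partner) and returns at 16; it moves the hydroboration to the small ring-A partner and forms the C4a–C4 bond instead. Carboalumination of 8 as in step 5 (via 9) and quenching with I2 gives the E vinyl iodide F8. Vinylation of 14 (K[CH2=CHBF3], PdCl2(dppf), Et3N, i-PrOH/H2O) gives the ring-A diene F9, and 9-BBN turns it into the ring-A alkylborane F10. Suzuki–Miyaura coupling of F10 with F8 (PdCl2(dppf), AsPh3, Cs2CO3, DMF/H2O) gives 16.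

**Further compounds**
F1 | step 9 | 2-[(2E,6E)-9-(6,6-dimethyl-5-oxocyclohex-1-en-1-yl)-2,3,6-trimethylnona-2,6-dien-1-yl]-6-methyl-1,4-phenylene bis(2,2-dimethylpropanoate) | CC1(C)C(CC/C=C(\C)CC/C(C)=C(C)/Cc2cc(OC(=O)C(C)(C)C)cc(C)c2OC(=O)C(C)(C)C)=CCCC1=O
F2 | step 9 | 2-[(2E,6E)-9-(5-hydroxy-6,6-dimethylcyclohex-1-en-1-yl)-2,3,6-trimethylnona-2,6-dien-1-yl]-6-methyl-1,4-phenylene bis(2,2-dimethylpropanoate) (carbinol centre racemic) | CC1(C)C(CC/C=C(\C)CC/C(C)=C(C)/Cc2cc(OC(=O)C(C)(C)C)cc(C)c2OC(=O)C(C)(C)C)=CCCC1O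
F3 | step 9 | 3-[(1S,4aR,5S,6S,8aR)-5-({2,5-bis[(2,2-dimethylpropanoyl)oxy]-3-methylphenyl}methyl)-5,6,8a-trimethyl-2-(propan-2-ylidene)decahydronaphthalen-1-yl]propanal | CC(C)(C)C(=O)Oc1cc(C)c(OC(=O)C(C)(C)C)c(C[C@]2(C)[C@H]3CCC(=C(C)C)[C@@H](CCC=O)[C@]3(C)CC[C@@H]2C)c1
F4 | step 9 | 3-[(1S,4aR,5S,6S,8aR)-5-({2,5-bis[(2,2-dimethylpropanoyl)oxy]-3-methylphenyl}methyl)-5,6,8a-trimethyl-2-(propan-2-ylidene)decahydronaphthalen-1-yl]propanoic acid | CC(C)(C)C(=O)Oc1cc(C)c(OC(=O)C(C)(C)C)c(C[C@]2(C)[C@H]3CCC(=C(C)C)[C@@H](CCC(=O)O)[C@]3(C)CC[C@@H]2C)c1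
F5 | step 4 | 3-bromo-4-hydroxy-5-methylphenyl 2,2-dimethylpropanoate | Cc1cc(OC(=O)C(C)(C)C)cc(Br)c1O
F6 | step 4 | 2-bromo-6-methyl-1,4-phenylene bis(2,2-dimethylpropanoate) | Cc1cc(OC(=O)C(C)(C)C)cc(Br)c1OC(=O)C(C)(C)C
F7 | step 4 | 2-methyl-6-(4,4,5,5-tetramethyl-1,3,2-dioxaborolan-2-yl)-1,4-phenylene bis(2,2-dimethylpropanoate) | Cc1cc(OC(=O)C(C)(C)C)cc(B2OC(C)(C)C(C)(C)O2)c1OC(=O)C(C)(C)C
F8 | step 8 | 2-[(2E,6E)-7-iodo-2,3,6-trimethylhepta-2,6-dien-1-yl]-6-methyl-1,4-phenylene bis(2,2-dimethylpropanoate) | I/C=C(\C)CC/C(C)=C(C)/Cc1cc(OC(=O)C(C)(C)C)cc(C)c1OC(=O)C(C)(C)C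
F9 | step 8 | 7-ethenyl-6,6-dimethyl-1,4-dioxaspiro[4.5]dec-7-ene | CC1(C)C(C=C)=CCCC12OCCO2
F10 | step 8 | 9-[2-(6,6-dimethyl-1,4-dioxaspiro[4.5]dec-7-en-7-yl)ethyl]-9-borabicyclo[3.3.1]nonane | CC1(C)C(CCB3C4CCCC3CCC4)=CCCC12OCCO2
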